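The pyran ring of the chroman (O1–C2–C3–C4–C4a–C8a) is cut at C2–C3 and at C4–C4a. C2 is a methylene on the aryl ether oxygen O1, and C4 is a carbinol carbon on the ring-A position ortho to O1. An aryl oxocarbenium ion (C2=O1+–C8a=C4a, a cationic 2-oxadiene) made from 2,3,4-trimethoxyphenol can therefore take up an (E)-β-aryl enol ether (C3=C4) in one oxa-Povarov annulation that forms both bonds and both stereocentres. The enol ether oxygen carries an (R)-1-phenylethyl group, which steers the C3 face, makes the isomers separable diastereomers, and leaves in the final hydrogenolysis together with the two benzyl ethers of the ring-B hydroquinone.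

Key step: step 6

Remark: the sense of face selection by the 1-phenylethyl group is assigned from the usual model for chiral benzylic enol ethers (s-trans C=C–O–C, carbinol C–H in the alkene plane, phenyl covering one face); should the opposite sense be found, (S)-1-phenylethanol is used in step 4, and in either case the C3 epimers are diastereomers that are separated after step 6.

Step 1
Reactants: 1 (2-hydroxy-3,4-dimethoxybenzaldehyde)
Product: 3 hydroquinone aldehyde (2,5-dihydroxy-3,4-dimethoxybenzaldehyde), via aryl sulfate potassium salt 2 (not isolated)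
Conditions: K2S2O8, aq NaOH, 5 °C → rt; then aq HCl, 70 °C
Reagents that add atoms: potassium peroxodisulfate, [K+].[K+].[O-]S(=O)(=O)OOS(=O)(=O)[O-]
Why: Elbs persulfate oxidation, in which the phenolate of 1 attacks a peroxide oxygen of peroxodisulfate through C5, the free position para to the phenolate oxygen (both ortho positions are substituted), and acid hydrolysis of the aryl sulfate 2 should give the hydroquinone.

Step 2
Reactants: 3 (2,5-dihydroxy-3,4-dimethoxybenzaldehyde)
Product: 4 bis-benzyl aldehyde (2,5-bis(benzyloxy)-3,4-dimethoxybenzaldehyde)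
Conditions: BnBr, K2CO3, DMF, 60 °C, under N2
Reagents that add atoms: benzyl bromide, BrCc1ccccc1
Why: Williamson ether synthesis (SN2 of both phenolates on benzyl bromide), which masks the oxidisable hydroquinone through the Lewis-acid step with groups that leave by hydrogenolysis at the end.

Step 3
Reactants: 4 (2,5-bis(benzyloxy)-3,4-dimethoxybenzaldehyde)
Product: 5 vinyl iodide (1,4-bis(benzyloxy)-5-[(E)-2-iodoethenyl]-2,3-dimethoxybenzene)
Conditions: CHI3, CrCl2, THF, 0 °C → rt
Reagents that add atoms: iodoform, IC(I)I
Why: Takai olefination, in which the geminal dichromium species from CHI3 and CrCl2 adds to the aldehyde and eliminates to give the (E)-vinyl iodide, the isomer normally favoured for aromatic aldehydes.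

Step 4
Reactants: 5 (1,4-bis(benzyloxy)-5-[(E)-2-iodoethenyl]-2,3-dimethoxybenzene); 6 ((R)-1-phenylethanol)
Product: 7 enol ether (1,4-bis(benzyloxy)-2,3-dimethoxy-5-{(E)-2-[(1R)-1-phenylethoxy]ethenyl}benzene)
Conditions: CuI (10 mol %), 3,4,7,8-tetramethyl-1,10-phenanthroline (20 mol %), Cs2CO3, toluene, 80 °C
Reagents that add atoms: none
Why: Ullmann-type copper-catalysed C–O cross-coupling of a vinyl iodide with an alcohol, which retains the E geometry of the alkene and does not touch the carbinol stereocentre of 6.

Step 5
Reactants: 8 (2,3,4-trimethoxyphenol)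
Product: 9 pivaloyloxymethyl ether ((2,3,4-trimethoxyphenoxy)methyl 2,2-dimethylpropanoate)
Conditions: chloromethyl pivalate, K2CO3, NaI (cat.), DMF, rt
Reagents that add atoms: chloromethyl pivalate, CC(C)(C)C(=O)OCCl
Why: SN2 O-alkylation of the phenolate by the chloromethyl ester under iodide catalysis, the standard way to aryl pivaloyloxymethyl ethers, with the hindered pivalate resisting acyl transfer to the phenolate.

Step 6
Reactants: 9 ((2,3,4-trimethoxyphenoxy)methyl 2,2-dimethylpropanoate); 7 (1,4-bis(benzyloxy)-2,3-dimethoxy-5-{(E)-2-[(1R)-1-phenylethoxy]ethenyl}benzene)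
Product: 12 annulation product ((3S,4R)-3-[2,5-bis(benzyloxy)-3,4-dimethoxyphenyl]-6,7,8-trimethoxy-4-[(1R)-1-phenylethoxy]-3,4-dihydro-2H-chromene), via aryl oxocarbenium triflate 10 (not isolated), via open-chain oxocarbenium triflate 11 (not isolated)
Conditions: TMSOTf (1.1 equiv, added slowly), 2,6-di-tert-butyl-4-methylpyridine (1.5 equiv), 4 Å MS, CH2Cl2, −78 → −40 °C; Et3N quench; chromatography to remove minor diastereomers
Reagents that add atoms: none
Why: Silyl activation of the pivalate carbonyl expels trimethylsilyl pivalate and leaves the aryl oxocarbenium ion 10, a cationic 2-oxadiene (C2=O1+–C8a=C4a); the electron-rich β-carbon of enol ether 7 (the future C3) adds to its methylene carbon to give oxocarbenium ion 11, whose C4 is then attacked by the ring-A carbon ortho to O1 (activated by O1 and by the para methoxy group), and loss of a proton restores the arene. The closest known reaction type is the oxa-Povarov reaction, the oxygen counterpart of the Povarov reaction, that is a stepwise inverse-electron-demand formal [4+2] annulation of an aryl oxocarbenium ion with an electron-rich alkene (Prins-type addition followed by Friedel–Crafts alkylation). The pyran ring is closed in a 6-exo-trig mode with respect to the C4=O+ bond, the attacking arene π bond being endocyclic. C3 is controlled by the (R)-1-phenylethyl group, whose phenyl ring covers the Si face of C3 in the s-trans enol ether with the carbinol C–H in the alkene plane, so that C2 is delivered to the Re face (3S); C4 follows from C3, because closure through a chair-like transition state with the aryl and alkoxy groups both pseudo-equatorial, the outcome also expected from the E alkene and favoured at equilibrium, gives the 3,4-trans ether (4R). The step needs ionisation on the aryloxy side (secured by the better acyloxy leaving group), C–C bond formation at the enol ether β-carbon ahead of oligomerisation (low temperature, hindered pyridine to trap protons, slow addition of TMSOTf) and ring closure at C4a, the only position of ring A that can reach C4. The minor C3 epimer is a diastereomer of 12 and is removed by chromatography.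

Step 7
Reactants: 12 ((3S,4R)-3-[2,5-bis(benzyloxy)-3,4-dimethoxyphenyl]-6,7,8-trimethoxy-4-[(1R)-1-phenylethoxy]-3,4-dihydro-2H-chromene)
Product: 13 target (2-[(3S,4R)-4-hydroxy-6,7,8-trimethoxy-3,4-dihydro-2H-chromen-3-yl]-5,6-dimethoxybenzene-1,4-diol)
Conditions: H2 (1 atm), Pd(OH)2/C, NaHCO3, EtOAc–THF, rt; filtration and concentration under argon
Reagents that add atoms: none
Why: Catalytic hydrogenolysis should cleave the two aryl benzyl ethers and the PhCH(CH3)–O bond of the C4 ether (the unhindered phenyl ring binds to palladium more readily than the pentasubstituted ring A), while the buffered neutral medium suppresses ionisation or hydrogenolysis at C4, so both stereocentres are retained.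

Compound list
1 | 2-hydroxy-3,4-dimethoxybenzaldehyde | COc1ccc(C=O)c(O)c1OC | starting material
2 | potassium 5-formyl-4-hydroxy-2,3-dimethoxyphenyl sulfate | COc1c(OC)c(OS(=O)(=O)[O-])cc(C=O)c1O.[K+] | intermediate
3 | 2,5-dihydroxy-3,4-dimethoxybenzaldehyde | COc1c(OC)c(O)cc(C=O)c1O | intermediate
4 | 2,5-bis(benzyloxy)-3,4-dimethoxybenzaldehyde | COc1c(OC)c(OCc2ccccc2)cc(C=O)c1OCc1ccccc1 | intermediate
5 | 1,4-bis(benzyloxy)-5-[(E)-2-iodoethenyl]-2,3-dimethoxybenzene | COc1c(OC)c(OCc2ccccc2)cc(/C=C/I)c1OCc1ccccc1 | intermediate
6 | (R)-1-phenylethanol | C[C@@H](O)c1ccccc1 | starting material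
7 | 1,4-bis(benzyloxy)-2,3-dimethoxy-5-{(E)-2-[(1R)-1-phenylethoxy]ethenyl}benzene | COc1c(OC)c(OCc2ccccc2)cc(/C=C/O[C@H](C)c2ccccc2)c1OCc1ccccc1 | intermediate
8 | 2,3,4-trimethoxyphenol | COc1ccc(O)c(OC)c1OC | starting material
9 | (2,3,4-trimethoxyphenoxy)methyl 2,2-dimethylpropanoate | COc1ccc(OCOC(=O)C(C)(C)C)c(OC)c1OC | intermediate
10 | methylidene(2,3,4-trimethoxyphenyl)oxonium triflate | COc1ccc([O+]=C)c(OC)c1OC.[O-]S(=O)(=O)C(F)(F)F | intermediate
11 | [(2S)-2-[2,5-bis(benzyloxy)-3,4-dimethoxyphenyl]-3-(2,3,4-trimethoxyphenoxy)propylidene][(1R)-1-phenylethyl]oxonium triflate | COc1ccc(OC[C@H](c2cc(OCc3ccccc3)c(OC)c(OC)c2OCc2ccccc2)C=[O+][C@H](C)c2ccccc2)c(OC)c1OC.[O-]S(=O)(=O)C(F)(F)F | intermediate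
12 | (3S,4R)-3-[2,5-bis(benzyloxy)-3,4-dimethoxyphenyl]-6,7,8-trimethoxy-4-[(1R)-1-phenylethoxy]-3,4-dihydro-2H-chromene | COc1cc2c(c(OC)c1OC)OC[C@H](c1cc(OCc3ccccc3)c(OC)c(OC)c1OCc1ccccc1)[C@H]2O[C@H](C)c1ccccc1 | intermediate
13 | 2-[(3S,4R)-4-hydroxy-6,7,8-trimethoxy-3,4-dihydro-2H-chromen-3-yl]-5,6-dimethoxybenzene-1,4-diol | COc1cc2c(c(OC)c1OC)OC[C@H](c1cc(O)c(OC)c(OC)c1O)[C@H]2O | target

Total step count: 7. Longest linear sequence: 6 steps (steps 1, 2, 3, 4, 6, 7).

Steps most likely to fail

Step 6. Three processes threaten it: weak facial discrimination at C3 by a small auxiliary three bonds away, ionisation of the new C4 ether with loss of 1-phenylethanol (elimination across C3–C4), and cationic oligomerisation of the enol ether. The fallback sets out from 7 and 9, gives up auxiliary control and lets the elimination run to completion. The same annulation would be carried out with TMSOTf in CH2Cl2 without base and warmed to 0 °C, to give the achiral 3-[2,5-bis(benzyloxy)-3,4-dimethoxyphenyl]-6,7,8-trimethoxy-2H-chromene F1. Both stereocentres would then be set by reagent-controlled asymmetric hydroboration–oxidation with monoisopinocampheylborane (IpcBH2, THF, −25 °C; then NaOH, H2O2). This is the Brown reaction of 1-arylcycloalkenes, with boron going to the less substituted C4 and syn addition of H and B making the product trans. The enantiomer of the borane is chosen from the Brown model, both being available from the two α-pinenes. The product would be (3S,4R)-3-[2,5-bis(benzyloxy)-3,4-dimethoxyphenyl]-6,7,8-trimethoxy-3,4-dihydro-2H-chromen-4-ol F2, whose two benzyl ethers are removed with H2 and Pd(OH)2/C to come back to the route at 13.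

Step 7. Hydrogenolysis may occur on the chroman side of the C4 oxygen (loss of the C4 oxygen) when the reaction is pushed to completion, and the free hydroquinone may be oxidised by air during filtration, so that end point and isolation work against each other. The fallback sets out from 12 and separates the two problems by a detour through the quinone oxidation level. The hydrogenolysis is stopped early and the crude material is oxidised deliberately (Ag2O, Et2O, rt) to the stable 5-[(3S,4R)-4-hydroxy-6,7,8-trimethoxy-3,4-dihydro-2H-chromen-3-yl]-2,3-dimethoxycyclohexa-2,5-diene-1,4-dione F3. F3 is purified by chromatography, with incompletely deprotected material recycled, and is then reduced without catalyst or hydrogen (aq Na2S2O4, EtOAc, under argon) to come back to the route at 13. The quinone detour does not prevent C4–O cleavage on the chroman side; it only allows an early stop and purification.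

Step 1. The phenolate may be degraded by sulfate radicals (oxidative polymerisation), and conversion to the sulfate ester is typically low in the Elbs reaction. The fallback sets out from 8 and builds the ring-B aldehyde from the other end. Oxidative demethylation of the para-methoxyphenol (PhI(OAc)2, MeCN–H2O, 0 °C) gives 2,3-dimethoxy-1,4-benzoquinone F4. Reduction (aq Na2S2O4) gives 2,3-dimethoxybenzene-1,4-diol F5, and benzylation (BnBr, K2CO3, DMF) gives the symmetrical 1,4-bis(benzyloxy)-2,3-dimethoxybenzene F6. Vilsmeier–Haack formylation (POCl3, DMF, 80 °C) at either of its two equivalent free positions comes back to the route at 4.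

Further compounds
F1 | step 6 | 3-[2,5-bis(benzyloxy)-3,4-dimethoxyphenyl]-6,7,8-trimethoxy-2H-chromene | COc1cc2c(c(OC)c1OC)OCC(c1cc(OCc3ccccc3)c(OC)c(OC)c1OCc1ccccc1)=C2
F2 | step 6 | (3S,4R)-3-[2,5-bis(benzyloxy)-3,4-dimethoxyphenyl]-6,7,8-trimethoxy-3,4-dihydro-2H-chromen-4-ol | COc1cc2c(c(OC)c1OC)OC[C@H](c1cc(OCc3ccccc3)c(OC)c(OC)c1OCc1ccccc1)[C@H]2O
F3 | step 7 | 5-[(3S,4R)-4-hydroxy-6,7,8-trimethoxy-3,4-dihydro-2H-chromen-3-yl]-2,3-dimethoxycyclohexa-2,5-diene-1,4-dione | COc1cc2c(c(OC)c1OC)OC[C@H](C1=CC(=O)C(OC)=C(OC)C1=O)[C@H]2O
F4 | step 1 | 2,3-dimethoxy-1,4-benzoquinone | COC1=C(OC)C(=O)C=CC1=O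
F5 | step 1 | 2,3-dimethoxybenzene-1,4-diol | COc1c(O)ccc(O)c1OC
F6 | step 1 | 1,4-bis(benzyloxy)-2,3-dimethoxybenzene | COc1c(OCc2ccccc2)ccc(OCc2ccccc2)c1OC
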